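**Plan**

1. Retrosynthesis: the five O–benzyl bonds are cut last. The C2–C3 bond of the pyranone (C-ring) is then cut by moving the C3 oxygen back between C2 and C3, which gives a seven-membered cyclic acetal (1,3-benzodioxepin-5-one). Its two acetal C–O bonds lead to an ω-hydroxy-2'-hydroxyacetophenone and 4-(benzyloxy)benzaldehyde; the ω-C–O bond, two ArO–Bn bonds and two aryl–CH2 bonds lead back to phloroacetophenone.
2. Enabling feature: C2 is both α to the ring oxygen O1 and benzylic to a para-oxygenated aryl (a latent oxocarbenium carbon). C3 is the oxygen-bearing α-carbon of the aryl ketone C4 (a latent enediol carbon). The C2–C3 bond is therefore an aldol bond whose C3 oxygen can act as the leaving group of an acetal.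
3. Forward order: the A-ring is completed first (twofold C-benzylation, twofold O-benzylation), then ω-hydroxylation, closure of the seven-membered acetal ring, contraction to the six-membered pyranone, and global hydrogenolysis.
4. Stereochemistry: the acetal is racemic and its stereocentre is erased on ionisation. C2 and C3 are both created in the ring contraction under a chiral Brønsted acid (C2 by the chiral counter-anion, C3 trans by the ring transition state and equilibration). No later step touches them.

Key step: step 6

Assumption: the sense of induction of the chiral acid in step 6 cannot be fixed on paper; the catalyst enantiomer is chosen to deliver the 2R series.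

**Step 1**
Reactants: 1 2',4',6'-trihydroxyacetophenone; 2 4-(benzyloxy)benzyl alcohol (2.2 equiv, slow addition)
Product: 3 1-{2,4,6-trihydroxy-3,5-bis[4-(benzyloxy)benzyl]phenyl}ethanone
Conditions: Sc(OTf)3 (10 mol%), MeCN, 50 °C
Reagents that add atoms: none
Why: Friedel–Crafts benzylation; the Lewis acid ionises the p-alkoxybenzyl alcohol to a stabilised benzylic cation, which should attack the two equivalent free ring positions of the phloroglucinol nucleus, and no stereocentre is formed.

**Step 2**
Reactants: 3; 4 benzyl bromide (2.1 equiv)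
Product: 5 1-{2,4-bis(benzyloxy)-3,5-bis[4-(benzyloxy)benzyl]-6-hydroxyphenyl}ethanone
Conditions: K2CO3 (2.5 equiv), DMF, 0 °C to rt
Reagents that add atoms: none
Why: Williamson O-alkylation; the 4-OH (para to the acetyl group, most acidic) and one of the two equivalent ortho-OH groups should react, while the last OH is held in a hydrogen bond to the ketone and is the least nucleophilic.

**Step 3**
Reactants: 5
Product: 8 1-{2,4-bis(benzyloxy)-3,5-bis[4-(benzyloxy)benzyl]-6-hydroxyphenyl}-2-hydroxyethanone, via silyl enol ether 6 (not isolated), via silyloxy ketone 7 (not isolated)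
Conditions: TMSOTf (2.5 equiv), Et3N, CH2Cl2, 0 °C; then mCPBA (1.1 equiv), CH2Cl2, −20 °C; then 1 M HCl, THF, rt
Reagents that add atoms: mCPBA, O=C(OO)c1cccc(Cl)c1 (the ω-oxygen); TMSOTf, C[Si](C)(C)OS(=O)(=O)C(F)(F)F (silyl groups of 6 and 7 only, removed in the same step)
Why: Rubottom oxidation; soft enolisation gives the silyl enol ether (the phenol is silylated as well), the peracid epoxidises the electron-rich enol double bond, silyl migration gives the α-silyloxy ketone, and dilute acid should remove both silyl groups without touching the benzyl ethers.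

**Step 4**
Reactants: 9 4-(benzyloxy)benzaldehyde
Product: 10 4-(benzyloxy)benzaldehyde dimethyl acetal
Conditions: HC(OMe)3, p-TsOH (cat.), MeOH, rt; Et3N quench
Reagents that add atoms: trimethyl orthoformate, COC(OC)OC; methanol, CO
Why: acid-catalysed acetalisation of an aldehyde, driven to completion by the orthoformate as water scavenger.

**Step 5**
Reactants: 8; 10 (1.5 equiv)
Product: 11 rac-6,8-bis(benzyloxy)-2-[4-(benzyloxy)phenyl]-7,9-bis[4-(benzyloxy)benzyl]-4H-1,3-benzodioxepin-5-one (ring atoms: aryl-O1, acetal C2, O3, C4H2, C5=O, C5a, C9a)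
Conditions: PPTS (10 mol%), 5 Å MS, toluene, 50 °C
Reagents that add atoms: none
Why: transacetalisation; the primary ω-OH should exchange first and the ortho-phenol then closes the seven-membered ring on the stabilised p-benzyloxybenzyl oxocarbenium ion, with methanol removal driving the equilibrium. The weak acid is chosen so that the ketone does not enolise, and the configuration of the new acetal centre is irrelevant.

**Step 6**
Reactants: 11
Product: 13 (2R,3R)-5,7-bis(benzyloxy)-2-[4-(benzyloxy)phenyl]-6,8-bis[4-(benzyloxy)benzyl]-3-hydroxychroman-4-one, via oxocarbenium enediol ion 12 (not isolated)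
Conditions: 3,3'-bis(2,4,6-triisopropylphenyl)-BINOL N-triflylphosphoramide (10 mol%, enantiomer chosen for 13), 5 Å MS, toluene, 0 to 40 °C
Reagents that add atoms: none
Why: Proposed new method: the chiral acid promotes enolisation of the ketone and heterolysis of the acetal C2–O3 bond (Petasis–Ferrier-type ionisation of an O-vinyl acetal) to give 12, an O-aryl oxocarbenium ion at C2 (stabilised by O1 and the p-benzyloxyphenyl group) tethered through the A-ring to an enediol and paired with the chiral anion; the enediol CH carbon then adds to the oxocarbenium carbon, so that the acetal carbon moves from O3 to the neighbouring carbon (formal [1,2] O-to-C shift), O3 leaves the ring as the 3-OH, and the seven-membered ring contracts to the six-membered pyranone. The closest known reaction types are the Lewis-acid [1,3] O-to-C ring contractions of cyclic vinyl acetals (Petasis–Ferrier rearrangement), [1,2]-Stevens shifts of acetal-derived oxonium ylides, and chiral-Brønsted-acid-catalysed additions of enols to oxocarbenium ion pairs. The pyranone ring closes by a 6-(enolendo)-endo-trig aldol-type attack. The racemic acetal centre is erased on ionisation, so both enantiomers of 11 converge; C2 is set by the chiral counter-anion, which is hydrogen-bonded to the enediol and shields one face of the planar oxocarbenium ion, and C3 is set trans to C2 by the half-chair transition state with both substituents pseudo-equatorial and is held there by acid-catalysed equilibration through the enol to the diequatorial isomer. The step needs C–C bond formation at the enediol CH carbon (six-membered aryl ketone) and not at the aryl-bearing carbon (five-membered 3-hydroxy-2,3-dihydrobenzofuran-3-carbaldehyde); this should be secured by the steric cost of a quaternary centre beside the di-ortho-substituted arene and by conjugation of the emerging aryl ketone, while the fully substituted A-ring excludes Friedel–Crafts capture of the cation and ionisation towards the phenol is reversible and non-productive.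

**Step 7**
Reactants: 13
Product: 14 gericudranin D, (2R,3R)-3,5,7-trihydroxy-2-(4-hydroxyphenyl)-6,8-bis(4-hydroxybenzyl)chroman-4-one
Conditions: H2 (1 atm), 10% Pd/C, EtOAc/MeOH, rt
Reagents that add atoms: none
Why: hydrogenolysis of five aryl benzyl ethers; under neutral conditions at rt the ring C2–O1 bond, the diarylmethane bonds and the ketone should survive, and neither C2 (no quinone methide opening) nor C3 (no enolisation) should epimerise.

**Compound list**

1 | 2',4',6'-trihydroxyacetophenone | CC(=O)c1c(O)cc(O)cc1O | starting material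
2 | 4-(benzyloxy)benzyl alcohol | OCc1ccc(OCc2ccccc2)cc1 | starting material
3 | 1-{2,4,6-trihydroxy-3,5-bis[4-(benzyloxy)benzyl]phenyl}ethanone | CC(=O)c1c(O)c(Cc2ccc(OCc3ccccc3)cc2)c(O)c(Cc2ccc(OCc3ccccc3)cc2)c1O | intermediate
4 | benzyl bromide | BrCc1ccccc1 | starting material
5 | 1-{2,4-bis(benzyloxy)-3,5-bis[4-(benzyloxy)benzyl]-6-hydroxyphenyl}ethanone | CC(=O)c1c(O)c(Cc2ccc(OCc3ccccc3)cc2)c(OCc2ccccc2)c(Cc2ccc(OCc3ccccc3)cc2)c1OCc1ccccc1 | intermediate
6 | trimethylsilyl enol ether of 5 with the phenol as its trimethylsilyl ether | C=C(O[Si](C)(C)C)c1c(O[Si](C)(C)C)c(Cc2ccc(OCc3ccccc3)cc2)c(OCc2ccccc2)c(Cc2ccc(OCc3ccccc3)cc2)c1OCc1ccccc1 | intermediate (not isolated)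
7 | 1-{2,4-bis(benzyloxy)-3,5-bis[4-(benzyloxy)benzyl]-6-(trimethylsilyloxy)phenyl}-2-(trimethylsilyloxy)ethanone | C[Si](C)(C)OCC(=O)c1c(O[Si](C)(C)C)c(Cc2ccc(OCc3ccccc3)cc2)c(OCc2ccccc2)c(Cc2ccc(OCc3ccccc3)cc2)c1OCc1ccccc1 | intermediate (not isolated)
8 | 1-{2,4-bis(benzyloxy)-3,5-bis[4-(benzyloxy)benzyl]-6-hydroxyphenyl}-2-hydroxyethanone | OCC(=O)c1c(O)c(Cc2ccc(OCc3ccccc3)cc2)c(OCc2ccccc2)c(Cc2ccc(OCc3ccccc3)cc2)c1OCc1ccccc1 | intermediate
9 | 4-(benzyloxy)benzaldehyde | O=Cc1ccc(OCc2ccccc2)cc1 | starting material
10 | 4-(benzyloxy)benzaldehyde dimethyl acetal | COC(OC)c1ccc(OCc2ccccc2)cc1 | intermediate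
11 | rac-6,8-bis(benzyloxy)-2-[4-(benzyloxy)phenyl]-7,9-bis[4-(benzyloxy)benzyl]-4H-1,3-benzodioxepin-5-one | O=C1COC(c2ccc(OCc3ccccc3)cc2)Oc2c(Cc3ccc(OCc4ccccc4)cc3)c(OCc3ccccc3)c(Cc3ccc(OCc4ccccc4)cc3)c(OCc3ccccc3)c21 | intermediate
12 | ring-opened O-aryl oxocarbenium ion carrying the enediol (cation of the ion pair with the catalyst anion) | OC=C(O)c1c(OCc2ccccc2)c(Cc2ccc(OCc3ccccc3)cc2)c(OCc2ccccc2)c(Cc2ccc(OCc3ccccc3)cc2)c1[O+]=Cc1ccc(OCc2ccccc2)cc1 | intermediate (not isolated)
13 | (2R,3R)-5,7-bis(benzyloxy)-2-[4-(benzyloxy)phenyl]-6,8-bis[4-(benzyloxy)benzyl]-3-hydroxychroman-4-one | O=C1c2c(OCc3ccccc3)c(Cc3ccc(OCc4ccccc4)cc3)c(OCc3ccccc3)c(Cc3ccc(OCc4ccccc4)cc3)c2O[C@H](c2ccc(OCc3ccccc3)cc2)[C@H]1O | intermediate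
14 | gericudranin D | O=C1c2c(O)c(Cc3ccc(O)cc3)c(O)c(Cc3ccc(O)cc3)c2O[C@H](c2ccc(O)cc2)[C@H]1O | target

**Step count**

Total steps: 7. Longest linear sequence: 6 (steps 1, 2, 3, 5, 6, 7).

**Steps most likely to fail**

Step 6. The ion-pair collapse may proceed with low enantioinduction, the C–C bond may form in part at the aryl-bearing enediol carbon (five-membered ring), or enolisation may be too slow so that the acetal only equilibrates. The fallback uses known chemistry, sets out from 5 and comes back at 13. The phenol of 5 is protected (NaH, MOMCl, DMF) to give 1-{2,4-bis(benzyloxy)-3,5-bis[4-(benzyloxy)benzyl]-6-(methoxymethoxy)phenyl}ethanone F1. Claisen–Schmidt condensation with 9 (KOH, EtOH/THF) gives the (E)-chalcone F2. Julia–Colonna epoxidation (poly-L-leucine, urea–H2O2, DBU, THF) should give the (αR,βS)-epoxy ketone F3. HCl in MeOH/THF then removes the MOM group, and the freed phenol opens the epoxide at the benzylic carbon with inversion (6-endo) to give 13.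

Step 5. Closure of a seven-membered mixed aryl alkyl acetal on a hindered, hydrogen-bonded phenol may be unfavourable at equilibrium, and oligomeric acetals or premature racemic ring contraction may intervene. The fallback sets out from 7 (obtained from step 3 by leaving out the acid hydrolysis, or from 8 by re-silylation) and comes back at 11. It is a kinetically driven silyl-transfer acetalisation of the bis-silyl ether with aldehyde 9 (TMSOTf cat., CH2Cl2, −78 °C), in which formation of the disiloxane makes ring closure irreversible; no new compound is made.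

Step 2. The hindered, ambident phloroglucinolate may undergo C-benzylation at the substituted ring carbons (dearomatisation), and over- or under-alkylation may occur. The fallback reverses the order of O- and C-benzylation; it sets out from 1 and comes back at 5. Compound 1 is O-benzylated first (BnBr, K2CO3, DMF), where the ring positions are still unsubstituted, to give 1-[2,4-bis(benzyloxy)-6-hydroxyphenyl]ethanone F4. Twofold Friedel–Crafts benzylation of F4 with 2 (Sc(OTf)3, MeCN) then gives 5.

**Further compounds**

F1 | step 6 | 1-{2,4-bis(benzyloxy)-3,5-bis[4-(benzyloxy)benzyl]-6-(methoxymethoxy)phenyl}ethanone | CC(=O)c1c(OCOC)c(Cc2ccc(OCc3ccccc3)cc2)c(OCc2ccccc2)c(Cc2ccc(OCc3ccccc3)cc2)c1OCc1ccccc1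
F2 | step 6 | (E)-1-{2,4-bis(benzyloxy)-3,5-bis[4-(benzyloxy)benzyl]-6-(methoxymethoxy)phenyl}-3-[4-(benzyloxy)phenyl]prop-2-en-1-one | O=C(/C=C/c1ccc(OCc2ccccc2)cc1)c1c(OCOC)c(Cc2ccc(OCc3ccccc3)cc2)c(OCc2ccccc2)c(Cc2ccc(OCc3ccccc3)cc2)c1OCc1ccccc1
F3 | step 6 | (2R,3S)-epoxide of F2, {2,4-bis(benzyloxy)-3,5-bis[4-(benzyloxy)benzyl]-6-(methoxymethoxy)phenyl}{(2R,3S)-3-[4-(benzyloxy)phenyl]oxiran-2-yl}methanone | O=C([C@@H]1O[C@H]1c1ccc(OCc2ccccc2)cc1)c1c(OCOC)c(Cc2ccc(OCc3ccccc3)cc2)c(OCc2ccccc2)c(Cc2ccc(OCc3ccccc3)cc2)c1OCc1ccccc1
F0 | step 5 | none | none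
F4 | step 2 | 1-[2,4-bis(benzyloxy)-6-hydroxyphenyl]ethanone | CC(=O)c1c(O)cc(OCc2ccccc2)cc1OCc1ccccc1
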